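The cyclohexane (C1 quaternary with methyl C10 and chlorovinyl C8=C9; C3 with Br and C7H2Br; C4 and C6 each CHCl) is disconnected at C1–C2. In the ring, C6–Cl is equatorial, on the face opposite C10 and on the same face as C4–Cl. A chair-like anti delivery of Cl+ to C6 and of carbon to C1 of a (Z)-alkene would leave exactly this pattern. One operation therefore makes C6–Cl and C1–C2, closes the only ring, sets C1 and C6 from C4, and unmasks the C3=C7 methylene for the final dibromination. The precursor is an open-chain (R)-allylic chloride flanked by a 2-substituted allyltrimethylsilane and a (Z,Z)-1-chloro-3-methyl-1,3-diene.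

Key step: step 9

Assumption: the sense of induction in step 5 follows the usual face-shielding model of the imidazolidinone enamine, and the (5S)-catalyst would be used if the opposite sense were found; atom labels C1–C10 are those of the overview.

Step 1
Reactants: 1 methyl 4,4-dimethoxybutanoate
Product: 2 4,4-dimethoxybutanal
Conditions: i-Bu2AlH (1.05 equiv), CH2Cl2, −78 °C; aq potassium sodium tartrate
Reagents that add atoms: none
Why: Partial ester reduction with i-Bu2AlH at −78 °C stops at the aluminium hemiacetal, which releases the aldehyde only on work-up, and the dimethyl acetal is inert to hydride.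

Step 2
Reactants: 2 4,4-dimethoxybutanal; 3 ethyltriphenylphosphonium bromide
Product: 7 (Z)-2-iodo-6,6-dimethoxyhex-2-ene, via ethylidene ylide 4 (not isolated), via iodoethylphosphonium iodide 5 (not isolated), via iodoethylidene ylide 6 (not isolated)
Conditions: 3, n-BuLi, THF, rt; I2, −78 °C; NaN(SiMe3)2, −20 °C; 2, −78 °C
Reagents that add atoms: iodine, II
Why: Stork–Zhao-type α-iodoalkylidene Wittig olefination, in which the non-stabilised iodo ylide 6 reacts under kinetic control through the cis-oxaphosphetane, so the C5 chain ends cis to iodine (Z) and methyl C10 trans to it, the geometry that C6=C1 needs later.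

Step 3
Reactants: 7 (Z)-2-iodo-6,6-dimethoxyhex-2-ene; 8 (Z)-1,2-dichloroethene
Product: 11 (1Z,3Z)-1-chloro-7,7-dimethoxy-3-methylhepta-1,3-diene, via alkenyllithium 9 (not isolated), via alkenylzinc chloride 10 (not isolated)
Conditions: t-BuLi (2.1 equiv), Et2O, −78 °C; ZnCl2, THF, −78 to 0 °C; 8 (5 equiv), Pd(PPh3)4 (5 mol %), THF, rt
Reagents that add atoms: none
Why: Negishi coupling, in which lithium–iodine exchange and transmetalation to zinc keep the alkene geometry, zerovalent palladium inserts with retention into one C–Cl bond of the excess (Z)-dichloride 8, and the C–Cl bond of the resulting chlorodiene is too unreactive with this catalyst to couple again.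

Step 4
Reactants: 11 (1Z,3Z)-1-chloro-7,7-dimethoxy-3-methylhepta-1,3-diene
Product: 12 (4Z,6Z)-7-chloro-5-methylhepta-4,6-dienal
Conditions: 1 M aq HCl, THF, 0 °C to rt
Reagents that add atoms: water, O
Why: Acid-catalysed acetal hydrolysis, too mild to protonate or isomerise the chlorodiene, unmasks the C3 aldehyde without a separate deprotection and oxidation.

Step 5
Reactants: 12 (4Z,6Z)-7-chloro-5-methylhepta-4,6-dienal
Product: 13 (2R,4Z,6Z)-2,7-dichloro-5-methylhepta-4,6-dienal
Conditions: (5R)-5-benzyl-2,2,3-trimethylimidazolidin-4-one·CF3CO2H (10 mol %), 2,3,4,5,6,6-hexachlorocyclohexa-2,4-dien-1-one (1.2 equiv), acetone, −30 °C; cold pentane work-up, used crude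
Reagents that add atoms: 2,3,4,5,6,6-hexachlorocyclohexa-2,4-dien-1-one, O=C1C(Cl)=C(Cl)C(Cl)=C(Cl)C1(Cl)Cl
Why: Enamine-catalysed asymmetric α-chlorination of an aldehyde, in which the benzyl group of the (5R)-imidazolidinone covers one face of the E-enamine, the quinone delivers Cl+ to the open face and sets C4 as R, and this mild Cl+ donor reacts with enamines but not with the chlorodiene.

Step 6
Reactants: 13 (2R,4Z,6Z)-2,7-dichloro-5-methylhepta-4,6-dienal
Product: 14 (2R,4Z,6Z)-2,7-dichloro-5-methylhepta-4,6-dienoic acid
Conditions: NaClO2, NaH2PO4, 2-methylbut-2-ene (20 equiv), t-BuOH–H2O, 0 °C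
Reagents that add atoms: sodium chlorite, [Na+].[O-]Cl=O
Why: Pinnick oxidation runs in a weakly acidic buffer in which the α-chloro aldehyde does not enolise, so C4 is kept, while the large excess of 2-methylbut-2-ene intercepts HOCl before it reaches the diene.

Step 7
Reactants: 14 (2R,4Z,6Z)-2,7-dichloro-5-methylhepta-4,6-dienoic acid
Product: 15 methyl (2R,4Z,6Z)-2,7-dichloro-5-methylhepta-4,6-dienoate
Conditions: Me3SiCHN2, toluene–MeOH, 0 °C
Reagents that add atoms: (trimethylsilyl)diazomethane, C[Si](C)(C)C=[N+]=[N-]
Why: Methyl esterification with (trimethylsilyl)diazomethane proceeds by protonation of the reagent and O-alkylation of the carboxylate, needs neither base nor carboxyl activation, and therefore leaves C4 untouched.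

Step 8
Reactants: 15 methyl (2R,4Z,6Z)-2,7-dichloro-5-methylhepta-4,6-dienoate; 16 (trimethylsilyl)methylmagnesium chloride
Product: 18 [(3R,5Z,7Z)-3,8-dichloro-6-methyl-2-methylideneocta-5,7-dien-1-yl]trimethylsilane (the =CH2 carbon is C2, the CH2Si carbon is C7), via bis(silylmethyl) carbinol 17 (not isolated)
Conditions: anhydrous CeCl3 (4 equiv), 16 (4 equiv), THF, −78 to 0 °C; cold aq NH4Cl; then SiO2, CH2Cl2, rt
Reagents that add atoms: none
Why: Cerium-mediated double addition of the (trimethylsilyl)methyl nucleophile to an ester followed by acid-type Peterson elimination of one β-hydroxysilane arm is the standard entry to 2-substituted allylsilanes, the weakly basic organocerium species should add faster than it enolises the α-chloro ester so that C4 keeps its configuration, and the cold quench keeps the chlorohydrin alkoxide from closing to an epoxide.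

Step 9
Reactants: 18 [(3R,5Z,7Z)-3,8-dichloro-6-methyl-2-methylideneocta-5,7-dien-1-yl]trimethylsilane
Product: 20 (1S,2S,4R)-2,4-dichloro-1-[(Z)-2-chloroethenyl]-1-methyl-5-methylidenecyclohexane, via beta-silyl cation 19 (not isolated)
Conditions: Et2SCl·SbCl6 (1.05 equiv, slow addition), 2,6-di-tert-butyl-4-methylpyridine (0.2 equiv), EtNO2, −78 °C, 10 min; aq Na2SO3–NaHCO3
Reagents that add atoms: chlorodiethylsulfonium hexachloroantimonate, CC[S+](Cl)CC.Cl[Sb-](Cl)(Cl)(Cl)(Cl)Cl
Why: Proposed new method: the chlorosulfonium salt hands Cl+ to C6, the alkyl-bearing end of the sterically twisted diene, creating a chloriranium/allyl cation with its charge mainly on tertiary C1; the =CH2 carbon C2 of the allylsilane bonds to C1 from the face opposite the new C6–Cl bond, and cation 19, stabilised by the C7–Si bond, loses Me3Si+ to chloride from SbCl6−, so the alkene can only appear as exocyclic C3=C7. The closest known reaction types are chlorosulfonium-initiated cation–olefin cyclisations of isolated trisubstituted alkenes and allylsilane-terminated cation–olefin cyclisations, whereas a conjugated chlorodiene as initiator in the presence of an allylsilane has no precedent. The single cyclohexane ring closes 6-endo-trig with respect to both the C6=C1 and the C2=C3 π bond, through a chair. The C6/C1 relationship is set by anti addition to the (Z)-alkene (C6–Cl and C10 equatorial, C8 axial, hence Cl trans to methyl), and the absolute sense of both centres is set by C4, whose C–Cl bond should sit equatorial, near the nodal plane of the reacting C2=C3 π bond where it drains it least, which places C6–Cl 1,3-cis to C4–Cl. The step needs site selectivity for C6=C1 over the allylsilane (helped by the trisubstituted donor alkene and by inductive deactivation of C2=C3 by the allylic C4 chloride), regioselectivity for C1 over C9 (attack at C9 would need an eight-membered ring) and retention of the (Z)-C8=C9 geometry (helped by −78 °C and rapid intramolecular capture). The hindered pyridine only removes adventitious acid that would protodesilylate 18.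

Step 10
Reactants: 20 (1S,2S,4R)-2,4-dichloro-1-[(Z)-2-chloroethenyl]-1-methyl-5-methylidenecyclohexane
Product: 21 (1S,2R,4S,5S)-1-bromo-1-(bromomethyl)-2,4-dichloro-5-[(Z)-2-chloroethenyl]-5-methylcyclohexane
Conditions: Br2 (1.0 equiv), CH2Cl2, −78 °C, dark
Reagents that add atoms: bromine, BrBr
Why: Electrophilic anti addition of bromine through a bromonium ion, in which the 1,1-disubstituted C3=C7 alkene is far more electron-rich than the neopentyl, chlorine-deactivated C8=C9 bond, Br+ engages the equatorial face away from the axial chlorovinyl group, and bromide opens the ion at tertiary C3 along the axial line, setting C3 with Br axial (cis to C4–Cl) and C7H2Br equatorial, which should also be the thermodynamically preferred arrangement.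

Compound list
1 | methyl 4,4-dimethoxybutanoate | COC(=O)CCC(OC)OC | starting material
2 | 4,4-dimethoxybutanal | O=CCCC(OC)OC | intermediate
3 | ethyltriphenylphosphonium bromide | CC[P+](c1ccccc1)(c1ccccc1)c1ccccc1.[Br-] | starting material
4 | ethylidenetriphenylphosphorane | CC=P(c1ccccc1)(c1ccccc1)c1ccccc1 | intermediate
5 | (1-iodoethyl)triphenylphosphonium iodide | CC(I)[P+](c1ccccc1)(c1ccccc1)c1ccccc1.[I-] | intermediate
6 | (1-iodoethylidene)triphenylphosphorane | CC(I)=P(c1ccccc1)(c1ccccc1)c1ccccc1 | intermediate
7 | (Z)-2-iodo-6,6-dimethoxyhex-2-ene (chain cis to iodine) | COC(OC)CC/C=C(C)\I | intermediate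
8 | (Z)-1,2-dichloroethene | Cl/C=C\Cl | starting material
9 | (6,6-dimethoxyhex-2-en-2-yl)lithium, chain cis to lithium | COC(OC)CC/C=C(C)\[Li] | intermediate
10 | (6,6-dimethoxyhex-2-en-2-yl)zinc chloride, chain cis to zinc | COC(OC)CC/C=C(C)\[Zn]Cl | intermediate
11 | (1Z,3Z)-1-chloro-7,7-dimethoxy-3-methylhepta-1,3-diene | COC(OC)CC/C=C(C)\C=C/Cl | intermediate
12 | (4Z,6Z)-7-chloro-5-methylhepta-4,6-dienal | O=CCC/C=C(C)\C=C/Cl | intermediate
13 | (2R,4Z,6Z)-2,7-dichloro-5-methylhepta-4,6-dienal | O=C[C@H](Cl)C/C=C(C)\C=C/Cl | intermediate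
14 | (2R,4Z,6Z)-2,7-dichloro-5-methylhepta-4,6-dienoic acid | OC(=O)[C@H](Cl)C/C=C(C)\C=C/Cl | intermediate
15 | methyl (2R,4Z,6Z)-2,7-dichloro-5-methylhepta-4,6-dienoate | COC(=O)[C@H](Cl)C/C=C(C)\C=C/Cl | intermediate
16 | (trimethylsilyl)methylmagnesium chloride | C[Si](C)(C)C[Mg]Cl | starting material
17 | (3R,5Z,7Z)-3,8-dichloro-6-methyl-1-(trimethylsilyl)-2-[(trimethylsilyl)methyl]octa-5,7-dien-2-ol | C[Si](C)(C)CC(O)(C[Si](C)(C)C)[C@H](Cl)C/C=C(C)\C=C/Cl | intermediate
18 | [(3R,5Z,7Z)-3,8-dichloro-6-methyl-2-methylideneocta-5,7-dien-1-yl]trimethylsilane | C[Si](C)(C)CC(=C)[C@H](Cl)C/C=C(C)\C=C/Cl | intermediate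
19 | (2R,4S,5S)-2,4-dichloro-5-[(Z)-2-chloroethenyl]-5-methyl-1-[(trimethylsilyl)methyl]cyclohexan-1-ylium hexachloroantimonate | C[C@@]1(/C=C\Cl)C[C+](C[Si](C)(C)C)[C@H](Cl)C[C@@H]1Cl.Cl[Sb-](Cl)(Cl)(Cl)(Cl)Cl | intermediate
20 | (1S,2S,4R)-2,4-dichloro-1-[(Z)-2-chloroethenyl]-1-methyl-5-methylidenecyclohexane | C[C@@]1(/C=C\Cl)CC(=C)[C@H](Cl)C[C@@H]1Cl | intermediate
21 | (1S,2R,4S,5S)-1-bromo-1-(bromomethyl)-2,4-dichloro-5-[(Z)-2-chloroethenyl]-5-methylcyclohexane | C[C@@]1(/C=C\Cl)C[C@@](Br)(CBr)[C@H](Cl)C[C@@H]1Cl | target

Total step count: 10. Longest linear sequence: 10 steps (1 to 21).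

Steps most likely to fail

1. Step 9.
- What may go wrong: Cl+ may transfer to the allylsilane instead of the diene (chlorodesilylation). A long-lived open allyl cation may erode the anti stereospecificity. Induction from C4 may be weak, and the chlorovinyl group may lose its Z geometry.
- Fallback: it sets out from 14 and comes back at 20, and it moves the chlorination to a stage where no allylsilane is present. Acid 14 is chlorolactonised (1,3-dichloro-5,5-dimethylhydantoin, CHCl3, −40 °C). This is the same anti addition, with the carboxyl oxygen instead of C2 attacking C1 in a 6-endo chair that keeps C4–Cl equatorial. It should give (3R,5S,6S)-3,5-dichloro-6-[(Z)-2-chloroethenyl]-6-methyloxan-2-one F1, a stage at which diastereomers can be separated. Reagent 16 with CeCl3 (THF, −78 °C, cold quench) converts the lactone carbonyl into (3R,5S,6S,7Z)-3,5,8-trichloro-6-methyl-1-(trimethylsilyl)-2-[(trimethylsilyl)methyl]oct-7-ene-2,6-diol F2. Silica gel then effects the Peterson elimination to (1Z,3S,4S,6R)-1,4,6-trichloro-3-methyl-7-[(trimethylsilyl)methyl]octa-1,7-dien-3-ol F3. BF3·OEt2 (CH2Cl2, −78 °C) ionises the tertiary allylic C1–OH, the neighbouring C6 chloride shields its own face, and the allylsilane closes the ring to 20. Halolactonisation, the cerium/Peterson allylsilane synthesis on lactones and Lewis acid-induced allylsilane cyclisation onto allylic alcohols are all established reaction types.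

2. Step 10.
- What may go wrong: facial selectivity at C3 may be poor. The axial chlorovinyl group hinders axial entry of bromide, and the bromonium ion may open at primary C7 instead of C3.
- Fallback: it sets out from 20 and comes back at 21, and it replaces kinetic by thermodynamic control. The bromination mixture, which would also contain (1R,2R,4S,5S)-1-bromo-1-(bromomethyl)-2,4-dichloro-5-[(Z)-2-chloroethenyl]-5-methylcyclohexane F4, is not separated. It is warmed with Et4NBr in MeCN at about 60 °C. Reversible ionisation of the tertiary C3–Br bond, assisted by the C7 bromine, is the mutarotation known for vicinal dibromides, and it equilibrates C3. Compound 21 has the small Br axial and C7H2Br equatorial, free of the syn-axial clash with C8, so it should be the favoured epimer.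

3. Step 8.
- What may go wrong: the α-chloro carbonyl stage may enolise with loss of configuration at C4. During the warming that an ester needs for the second addition, the alkoxide may close onto C4 with loss of chloride.
- Fallback: it sets out from 14 and comes back at 17, and it makes the two C–C bonds one at a time. Acid 14 is coupled with MeNHOMe·HCl (EDC·HCl, N-methylmorpholine, CH2Cl2, 0 °C) to (2R,4Z,6Z)-2,7-dichloro-N-methoxy-N,5-dimethylhepta-4,6-dienamide F5. One equivalent of 16 (THF, −40 °C) adds and stops at the chelated tetrahedral adduct. A cold neutral work-up then gives (3R,5Z,7Z)-3,8-dichloro-6-methyl-1-(trimethylsilyl)octa-5,7-dien-2-one F6. This ketone takes up the organocerium reagent from 16 and CeCl3 within minutes at −78 °C and is quenched cold, so the alkoxide never reaches a temperature at which it displaces chloride. The product is carbinol 17, which continues as in step 8.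

Further compounds
F1 | step 9 | (3R,5S,6S)-3,5-dichloro-6-[(Z)-2-chloroethenyl]-6-methyloxan-2-one | C[C@@]1(/C=C\Cl)OC(=O)[C@H](Cl)C[C@@H]1Cl
F2 | step 9 | (3R,5S,6S,7Z)-3,5,8-trichloro-6-methyl-1-(trimethylsilyl)-2-[(trimethylsilyl)methyl]oct-7-ene-2,6-diol | C[Si](C)(C)CC(O)(C[Si](C)(C)C)[C@H](Cl)C[C@H](Cl)[C@@](C)(O)/C=C\Cl
F3 | step 9 | (1Z,3S,4S,6R)-1,4,6-trichloro-3-methyl-7-[(trimethylsilyl)methyl]octa-1,7-dien-3-ol | C[Si](C)(C)CC(=C)[C@H](Cl)C[C@H](Cl)[C@@](C)(O)/C=C\Cl
F4 | step 10 | (1R,2R,4S,5S)-1-bromo-1-(bromomethyl)-2,4-dichloro-5-[(Z)-2-chloroethenyl]-5-methylcyclohexane | C[C@@]1(/C=C\Cl)C[C@](Br)(CBr)[C@H](Cl)C[C@@H]1Cl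
F5 | step 8 | (2R,4Z,6Z)-2,7-dichloro-N-methoxy-N,5-dimethylhepta-4,6-dienamide | CON(C)C(=O)[C@H](Cl)C/C=C(C)\C=C/Cl
F6 | step 8 | (3R,5Z,7Z)-3,8-dichloro-6-methyl-1-(trimethylsilyl)octa-5,7-dien-2-one | C[Si](C)(C)CC(=O)[C@H](Cl)C/C=C(C)\C=C/Cl
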